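## Retrosynthetic overview

1. The target comes from the 7-oxo methoxyquinone lactone 27 by C7 reduction, acetylation and O-demethylation; 27 comes from an oxygen-bridged cycloadduct, where base cleaves the C8–O bond (creating the quinone C8=C9) and the freed C10 oxygen closes the γ-lactone on C19.
2. Key disconnection (step 12): C10–C20 and C8–C9 together, by intramolecular cycloaddition of the carbonyl ylide C10=O(+)–C8(−), generated from 2-diazo-1,3-dione 21 with Rh2(OAc)4, onto a tethered vinyl group; rings B and C close in the same event.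
3. Enabling feature: ring B is a cycloheptane carrying oxygen on C10 and on C7 and sharing C8=C9 with ring C, that is, an opened 8-oxabicyclo[3.2.1]octan-2-one; C9 is α to the C11 quinone carbonyl, so the temporary C10–O–C8 bridge can be expelled by β-elimination.
4. 21 comes from aldehyde 7 (ring A; C4 and C5 set by copper-catalysed conjugate methylation and intramolecular alkylation through a temporary δ-lactone) and diazoketone 18 (tether whose E enol ether comes from a directed vinyl lithiation).
5. Ring order: ring A (from 1), temporary δ-lactone (made in step 2, opened in step 3), rings B and C together (step 12), quinone and γ-lactone (step 14).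

Key step: step 12

Remark on numbering: C1–C20 in names and comments are the skeleton numbers of the target (ring A: C1–C5, C10; ring B: C5–C10, C20; ring C: C8, C9, C11–C14; C19 is the lactone carbonyl); β is the face of the lactone bridge.

Assumption: C11 of the tether is carried as both configurations from step 7 until it becomes a carbonyl carbon in step 14, and the C7 carbinol of 20 is a mixture that is oxidised in step 11; these atoms carry no descriptor in 13–24.

## Route

Step 1
Reactants: 1 3-oxocyclohex-1-ene-1-carboxylic acid; 2 2-iodoethanol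
Product: 3 2-iodoethyl 3-oxocyclohex-1-ene-1-carboxylate
Conditions: DCC, DMAP (cat.), CH2Cl2, 0 °C → rt
Reagents that add atoms: none
Why: Steglich esterification of the conjugated acid with a primary alcohol installs the iodoethyl ester that later serves as a tether; no stereocentre is formed.

Step 2
Reactants: 3 2-iodoethyl 3-oxocyclohex-1-ene-1-carboxylate
Product: 5 (1S,6S)-1-methyl-3-oxabicyclo[4.4.0]decane-2,7-dione, via methylzinc enolate 4 (not isolated)
Conditions: Me2Zn, Cu(OTf)2 (5 mol %), chiral sulfonate-bridged N-heterocyclic carbene ligand (added as its imidazolinium salt; the enantiomer that gives the 4S centre), Et2O, −30 °C; then DMPU, 0 → 40 °C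
Reagents that add atoms: dimethylzinc, C[Zn]C
Why: Copper-catalysed asymmetric conjugate addition of methyl to the enone β-carbon sets the C4 quaternary centre under ligand control and gives a regiodefined zinc enolate, whose intramolecular 6-exo-tet C-alkylation by the ester-bound iodide (Michael-initiated ring closure) can reach C5 only from the ester face, which sets H-5 cis to the C4 methyl in a cis-fused δ-lactone.

Step 3
Reactants: 5 (1S,6S)-1-methyl-3-oxabicyclo[4.4.0]decane-2,7-dione
Product: 6 (1S,2S)-2-(2-hydroxyethyl)-N-methoxy-N,1-dimethyl-3-oxocyclohexane-1-carboxamide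
Conditions: MeNHOMe·HCl, Me2AlCl, CH2Cl2, 0 °C → rt; used at once
Reagents that add atoms: N,O-dimethylhydroxylamine hydrochloride, CNOC.Cl
Why: Aluminium-amide aminolysis of the lactone to the N-methoxy-N-methyl amide is non-basic, so the epimerisable C5 centre next to the ketone is untouched; it frees the C7 hydroxyl and keeps C19 as an acyl donor for the final lactone.

Step 4
Reactants: 6 (1S,2S)-2-(2-hydroxyethyl)-N-methoxy-N,1-dimethyl-3-oxocyclohexane-1-carboxamide
Product: 7 (1S,2S)-N-methoxy-N,1-dimethyl-3-oxo-2-(2-oxoethyl)cyclohexane-1-carboxamide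
Conditions: Dess–Martin periodinane, NaHCO3, CH2Cl2, 0 °C → rt
Reagents that add atoms: none
Why: Dess–Martin oxidation converts the primary alcohol into the C7 aldehyde under buffered conditions that do not epimerise C5.

Step 5
Reactants: 8 3-methylbutanoyl chloride
Product: 9 3-methyl-1-(morpholin-4-yl)butan-1-one
Conditions: morpholine, Et3N, CH2Cl2, 0 °C
Reagents that add atoms: morpholine, C1COCCN1
Why: Schotten–Baumann-type N-acylation gives a tertiary amide that can direct lithiation and later be turned into a ketone.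

Step 6
Reactants: 9 3-methyl-1-(morpholin-4-yl)butan-1-one
Product: 11 (E)-3-methoxy-1-(morpholin-4-yl)-2-(propan-2-yl)prop-2-en-1-one, via lithium formyl enolate 10 (not isolated)
Conditions: LiN(iPr)2, THF, −78 °C; HCO2Me, −78 → 0 °C; then Me2SO4, DMPU, rt
Reagents that add atoms: methyl formate, COC=O; dimethyl sulfate, COS(=O)(=O)OC
Why: Claisen formylation of the amide enolate followed by O-methylation of the formyl enolate (the standard β-methoxyacrylate construction) should give the thermodynamically preferred E enol ether with the methoxy group trans to the carbonyl.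

Step 7
Reactants: 11 (E)-3-methoxy-1-(morpholin-4-yl)-2-(propan-2-yl)prop-2-en-1-one; 12 acrolein
Product: 15 (E)-4-(tert-butyldimethylsilyloxy)-3-methoxy-1-(morpholin-4-yl)-2-(propan-2-yl)hexa-2,5-dien-1-one, via vinyllithium 13 (not isolated), via lithium alkoxide 14 (not isolated)
Conditions: LiN(iPr)2, THF, −78 °C; acrolein, −78 °C; then TBSOTf, −78 → 0 °C
Reagents that add atoms: tert-butyldimethylsilyl trifluoromethanesulfonate, CC(C)(C)[Si](C)(C)OS(=O)(=O)C(F)(F)F
Why: Carbonyl-directed vinylic lithiation of the β-alkoxyacrylamide at the hydrogen cis to the amide, 1,2-addition to acrolein and in situ O-silylation proceed with retention at the vinyl carbon, which places C11 cis to the acyl carbon (the geometry ring C needs); the new carbinol centre C11 is formed without control and is erased in step 14.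

Step 8
Reactants: 15 (E)-4-(tert-butyldimethylsilyloxy)-3-methoxy-1-(morpholin-4-yl)-2-(propan-2-yl)hexa-2,5-dien-1-one
Product: 16 (E)-5-(tert-butyldimethylsilyloxy)-4-methoxy-3-(propan-2-yl)hepta-3,6-dien-2-one
Conditions: MeLi, THF, −78 → 0 °C; aq. NH4Cl
Reagents that add atoms: methyllithium, [Li]C
Why: Addition of methyllithium to the morpholine amide gives a stable tetrahedral adduct that collapses to the methyl ketone only on work-up (ketone synthesis from a tertiary amide); the alkene geometry is untouched.

Step 9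
Reactants: 16 (E)-5-(tert-butyldimethylsilyloxy)-4-methoxy-3-(propan-2-yl)hepta-3,6-dien-2-one
Product: 18 (E)-5-(tert-butyldimethylsilyloxy)-1-diazo-4-methoxy-3-(propan-2-yl)hepta-3,6-dien-2-one, via trifluoroacetyl diketone 17 (not isolated)
Conditions: LiN(SiMe3)2, THF, −78 °C; CF3CO2CH2CF3; then MsN3, Et3N, H2O, MeCN, rt
Reagents that add atoms: methanesulfonyl azide, CS(=O)(=O)N=[N+]=[N-]
Why: Detrifluoroacetylative Regitz diazo transfer: the kinetic α'-enolate of the vinylogous ester is trifluoroacetylated, and the activated diketone takes up the diazo group with loss of the trifluoroacetyl group.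

Step 10
Reactants: 18 (E)-5-(tert-butyldimethylsilyloxy)-1-diazo-4-methoxy-3-(propan-2-yl)hepta-3,6-dien-2-one; 7 (1S,2S)-N-methoxy-N,1-dimethyl-3-oxo-2-(2-oxoethyl)cyclohexane-1-carboxamide
Product: 20 (1S,2S)-2-[(5E)-7-(tert-butyldimethylsilyloxy)-3-diazo-2-hydroxy-6-methoxy-4-oxo-5-(propan-2-yl)nona-5,8-dien-1-yl]-N-methoxy-N,1-dimethyl-3-oxocyclohexane-1-carboxamide, via lithiated diazoketone 19 (not isolated)
Conditions: LiN(iPr)2, THF, −78 °C; then 7, −78 °C; AcOH quench at −78 °C
Reagents that add atoms: none
Why: Aldol-type addition of a lithiated α-diazoketone to an aldehyde is fast at −78 °C and selective for the aldehyde over the hindered ketone and the amide, and the weakly basic nucleophile leaves C5 alone; the new C7 carbinol centre is uncontrolled and is oxidised in step 11.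

Step 11
Reactants: 20 (the aldol adduct of step 10)
Product: 21 (1S,2S)-2-[(5E)-7-(tert-butyldimethylsilyloxy)-3-diazo-6-methoxy-2,4-dioxo-5-(propan-2-yl)nona-5,8-dien-1-yl]-N-methoxy-N,1-dimethyl-3-oxocyclohexane-1-carboxamide
Conditions: Dess–Martin periodinane, NaHCO3, CH2Cl2, 0 °C → rt
Reagents that add atoms: none
Why: Dess–Martin oxidation of a β-hydroxy-α-diazoketone gives the 2-diazo-1,3-dione without loss of the diazo group and removes the C7 carbinol centre.

Step 12
Reactants: 21 (the 2-diazo-1,3-dione of step 11)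
Product: 23 N-methoxy-N-methyl 11-(tert-butyldimethylsilyloxy)-8β,10β-epoxy-12-methoxy-7,14-dioxoicetex-12-en-19-amide (4α-methyl; H-5α; H-9α), via carbonyl ylide 22 (not isolated)
Conditions: Rh2(OAc)4 (2 mol %), benzene, 80 °C, slow addition of 21 at high dilution
Reagents that add atoms: none
Why: Rh2(OAc)4 turns the 2-diazo-1,3-dione into a metal-bound carbene at C8, which is captured by the C10 ketone oxygen (six-membered ring O, C10, C5, C6, C7, C8) to give carbonyl ylide 22, and the C10–O–C8 dipole then adds suprafacially across the tethered vinyl group to form C10–C20 and C8–C9 in one concerted [3+2] event, formally a [5+2] annulation of the unit C10–C5–C6–C7–C8 with C20=C9. The closest known reaction type is the tandem carbonyl ylide formation and intramolecular 1,3-dipolar cycloaddition of α-diazo diketones, which gives 8-oxabicyclo[3.2.1]octan-2-ones. Ring B (the seven-membered carbocycle, temporarily oxygen-bridged between C10 and C8) is closed by both new bonds as the cycloaddition ring itself, and ring C (six-membered) is closed by the C8–C9 bond through the four-atom tether C14–C13–C12–C11, fused exo on the two-carbon bridge; the tether also fixes the regiochemistry (C9 to C8, C20 to C10). C10 is controlled by C5: the alkene adds to the ylide face opposite the quaternary C4 substituent of C5 (syn to H-5), so C20 becomes α and the bridging oxygen β, cis to the C19 carboxamide; C8 follows from the suprafacial addition and C9 from the tether, both are erased in step 14, and the E enol ether from step 7 is what lets the vinyl group reach C8. The step needs the carbene to be taken by the C10 ketone rather than by the allylic C11–H bond, the vinyl group or the amide oxygen; the six-membered geometry of the ketone attack and the high nucleophilicity of a ketone oxygen towards an acceptor-substituted carbene should secure this.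

Step 13
Reactants: 23 (the cycloadduct of step 12)
Product: 24 N-methoxy-N-methyl 8β,10β-epoxy-11-hydroxy-12-methoxy-7,14-dioxoicetex-12-en-19-amide
Conditions: HF·pyridine, pyridine, THF, 0 °C → rt
Reagents that add atoms: none
Why: Fluoride-mediated cleavage of the secondary silyl ether under buffered, weakly acidic conditions leaves the vinylogous ester, the α-alkoxy diketone and the oxygen bridge intact.

Step 14
Reactants: 24 (the alcohol of step 13)
Product: 27 12-methoxy-7,11,14-trioxoicetexa-8,12-dien-19,10β-olide, via C11 ketone 25 (not isolated), via hydroxy quinone amide 26 (not isolated)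
Conditions: Dess–Martin periodinane, NaHCO3, CH2Cl2, 0 °C → rt; aq. Na2S2O3 wash; then DBU, CH2Cl2, rt; then CSA, 40 °C
Reagents that add atoms: none
Why: Dess–Martin oxidation of C11 makes H-9 acidic, so E1cB β-elimination expels the C8 oxygen and creates the quinone C8=C9 while erasing C8, C9 and C11; the freed 10β-oxygen, 1,3-diaxial to the C19 amide, then lactonises by intramolecular acyl substitution with loss of N,O-dimethylhydroxylamine.

Step 15
Reactants: 27 12-methoxy-7,11,14-trioxoicetexa-8,12-dien-19,10β-olide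
Product: 29 7α-hydroxy-12-methoxy-11,14-dioxoicetexa-8,12-dien-19,10β-olide, via hydroquinone alcohol 28 (not isolated)
Conditions: NaBH4, CeCl3·7H2O, MeOH/THF, −40 → 0 °C; then air, EtOAc, rt
Reagents that add atoms: none
Why: Luche reduction: the quinone is first reduced to the hydroquinone and then the C7 ketone is reduced; the carbonyl is twisted out of the ring C plane by the peri C14 oxygen, so hydride should enter from the open β face rather than from the α face inside the ring B cavity (H-5α, H-20α), giving the quasi-axial 7α-alcohol, and air reoxidises the hydroquinone.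

Step 16
Reactants: 29 7α-hydroxy-12-methoxy-11,14-dioxoicetexa-8,12-dien-19,10β-olide
Product: 30 7α-acetoxy-12-methoxy-11,14-dioxoicetexa-8,12-dien-19,10β-olide
Conditions: Ac2O, pyridine, DMAP (cat.), CH2Cl2, 0 °C → rt
Reagents that add atoms: acetic anhydride, CC(=O)OC(C)=O
Why: DMAP-catalysed O-acylation of the secondary alcohol proceeds with retention at C7.

Step 17
Reactants: 30 7α-acetoxy-12-methoxy-11,14-dioxoicetexa-8,12-dien-19,10β-olide
Product: 31 7α-acetoxy-6,7-dihydroicetexone
Conditions: BCl3, CH2Cl2, −78 → −20 °C; aq. NaHCO3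
Reagents that add atoms: none
Why: Lewis-acid ether cleavage: BCl3 chelates the C11 carbonyl and the neighbouring methoxy oxygen of the vinylogous ester and chloride removes the methyl group at low temperature, where the secondary acetate and the γ-lactone should be inert; no stereocentre is touched.

## Compound list

1 | 3-oxocyclohex-1-ene-1-carboxylic acid | O=C1CCCC(C(=O)O)=C1 | starting material
2 | 2-iodoethanol | OCCI | starting material
3 | 2-iodoethyl 3-oxocyclohex-1-ene-1-carboxylate | O=C1CCCC(C(=O)OCCI)=C1 | intermediate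
4 | 2-iodoethyl (1S)-1-methyl-3-[(methylzincio)oxy]cyclohex-2-ene-1-carboxylate (methylzinc enolate) | ICCOC(=O)[C@@]1(C)CCCC(O[Zn]C)=C1 | intermediate
5 | (1S,6S)-1-methyl-3-oxabicyclo[4.4.0]decane-2,7-dione (cis-fused keto δ-lactone; C4 methyl and H-5 cis) | C1C[C@@H]2C(=O)CCC[C@]2(C)C(=O)O1 | intermediate
6 | (1S,2S)-2-(2-hydroxyethyl)-N-methoxy-N,1-dimethyl-3-oxocyclohexane-1-carboxamide | CON(C)C(=O)[C@@]1(C)CCCC(=O)[C@H]1CCO | intermediate
7 | (1S,2S)-N-methoxy-N,1-dimethyl-3-oxo-2-(2-oxoethyl)cyclohexane-1-carboxamide | CON(C)C(=O)[C@@]1(C)CCCC(=O)[C@H]1CC=O | intermediate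
8 | 3-methylbutanoyl chloride | CC(C)CC(Cl)=O | starting material
9 | 3-methyl-1-(morpholin-4-yl)butan-1-one | CC(C)CC(=O)N1CCOCC1 | intermediate
10 | lithium enolate of 2-formyl-3-methyl-1-(morpholin-4-yl)butan-1-one | [Li+].[O-]C=C(C(C)C)C(=O)N1CCOCC1 | intermediate
11 | (E)-3-methoxy-1-(morpholin-4-yl)-2-(propan-2-yl)prop-2-en-1-one | CO/C=C(\C(C)C)C(=O)N1CCOCC1 | intermediate
12 | acrolein (prop-2-enal) | C=CC=O | starting material
13 | [1-methoxy-3-(morpholin-4-yl)-3-oxo-2-(propan-2-yl)prop-1-en-1-yl]lithium (lithium cis to the amide carbonyl) | CO/C([Li])=C(\C(C)C)C(=O)N1CCOCC1 | intermediate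
14 | lithium (E)-4-methoxy-6-(morpholin-4-yl)-6-oxo-5-(propan-2-yl)hexa-1,4-dien-3-olate | [Li+].CO/C(C([O-])C=C)=C(\C(C)C)C(=O)N1CCOCC1 | intermediate
15 | (E)-4-(tert-butyldimethylsilyloxy)-3-methoxy-1-(morpholin-4-yl)-2-(propan-2-yl)hexa-2,5-dien-1-one (both configurations at C4 of the chain) | CO/C(C(O[Si](C)(C)C(C)(C)C)C=C)=C(\C(C)C)C(=O)N1CCOCC1 | intermediate
16 | (E)-5-(tert-butyldimethylsilyloxy)-4-methoxy-3-(propan-2-yl)hepta-3,6-dien-2-one | CO/C(C(O[Si](C)(C)C(C)(C)C)C=C)=C(\C(C)C)C(C)=O | intermediate
17 | (E)-7-(tert-butyldimethylsilyloxy)-1,1,1-trifluoro-6-methoxy-5-(propan-2-yl)nona-5,8-diene-2,4-dione | CO/C(C(O[Si](C)(C)C(C)(C)C)C=C)=C(\C(C)C)C(=O)CC(=O)C(F)(F)F | intermediate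
18 | (E)-5-(tert-butyldimethylsilyloxy)-1-diazo-4-methoxy-3-(propan-2-yl)hepta-3,6-dien-2-one | CO/C(C(O[Si](C)(C)C(C)(C)C)C=C)=C(\C(C)C)C(=O)C=[N+]=[N-] | intermediate
19 | 1-lithio derivative of diazoketone 18 | CO/C(C(O[Si](C)(C)C(C)(C)C)C=C)=C(\C(C)C)C(=O)C([Li])=[N+]=[N-] | intermediate
20 | (1S,2S)-2-[(5E)-7-(tert-butyldimethylsilyloxy)-3-diazo-2-hydroxy-6-methoxy-4-oxo-5-(propan-2-yl)nona-5,8-dien-1-yl]-N-methoxy-N,1-dimethyl-3-oxocyclohexane-1-carboxamide (both configurations at the two carbinol carbons) | CON(C)C(=O)[C@@]1(C)CCCC(=O)[C@H]1CC(O)C(=[N+]=[N-])C(=O)/C(C(C)C)=C(/OC)C(O[Si](C)(C)C(C)(C)C)C=C | intermediate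
21 | (1S,2S)-2-[(5E)-7-(tert-butyldimethylsilyloxy)-3-diazo-6-methoxy-2,4-dioxo-5-(propan-2-yl)nona-5,8-dien-1-yl]-N-methoxy-N,1-dimethyl-3-oxocyclohexane-1-carboxamide | CON(C)C(=O)[C@@]1(C)CCCC(=O)[C@H]1CC(=O)C(=[N+]=[N-])C(=O)/C(C(C)C)=C(/OC)C(O[Si](C)(C)C(C)(C)C)C=C | intermediate
22 | six-membered carbonyl ylide from 21 (zwitterion C10=O(+)–C8(−) in the ring O, C10, C5, C6, C7, C8; C8 carries the C14 acyl tether) | CON(C)C(=O)[C@@]1(C)CCCC2=[O+][C-](C(=O)C[C@@H]12)C(=O)/C(C(C)C)=C(/OC)C(O[Si](C)(C)C(C)(C)C)C=C | intermediate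
23 | N-methoxy-N-methyl 11-(tert-butyldimethylsilyloxy)-8β,10β-epoxy-12-methoxy-7,14-dioxoicetex-12-en-19-amide (4α-methyl; H-5α; H-9α; both C11 epimers) | CON(C)C(=O)[C@@]1(C)CCC[C@@]23O[C@]4(C(=O)C[C@@H]12)C(=O)C(C(C)C)=C(OC)C(O[Si](C)(C)C(C)(C)C)[C@@H]4C3 | intermediate
24 | N-methoxy-N-methyl 8β,10β-epoxy-11-hydroxy-12-methoxy-7,14-dioxoicetex-12-en-19-amide | CON(C)C(=O)[C@@]1(C)CCC[C@@]23O[C@]4(C(=O)C[C@@H]12)C(=O)C(C(C)C)=C(OC)C(O)[C@@H]4C3 | intermediate
25 | N-methoxy-N-methyl 8β,10β-epoxy-12-methoxy-7,11,14-trioxoicetex-12-en-19-amide | CON(C)C(=O)[C@@]1(C)CCC[C@@]23O[C@]4(C(=O)C[C@@H]12)C(=O)C(C(C)C)=C(OC)C(=O)[C@@H]4C3 | intermediate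
26 | N-methoxy-N-methyl 10β-hydroxy-12-methoxy-7,11,14-trioxoicetexa-8,12-dien-19-amide | CON(C)C(=O)[C@@]1(C)CCC[C@]2(O)CC3=C(C(=O)C[C@@H]12)C(=O)C(C(C)C)=C(OC)C3=O | intermediate
27 | 12-methoxy-7,11,14-trioxoicetexa-8,12-dien-19,10β-olide | O=C1C[C@@H]2[C@]3(CCC[C@]2(C)C(=O)O3)CC2=C1C(=O)C(C(C)C)=C(OC)C2=O | intermediate
28 | 7α,11,14-trihydroxy-12-methoxyicetexa-8,11,13-trien-19,10β-olide | O[C@@H]1C[C@@H]2[C@]3(CCC[C@]2(C)C(=O)O3)Cc2c1c(O)c(C(C)C)c(OC)c2O | intermediate
29 | 7α-hydroxy-12-methoxy-11,14-dioxoicetexa-8,12-dien-19,10β-olide | O[C@@H]1C[C@@H]2[C@]3(CCC[C@]2(C)C(=O)O3)CC2=C1C(=O)C(C(C)C)=C(OC)C2=O | intermediate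
30 | 7α-acetoxy-12-methoxy-11,14-dioxoicetexa-8,12-dien-19,10β-olide | CC(=O)O[C@@H]1C[C@@H]2[C@]3(CCC[C@]2(C)C(=O)O3)CC2=C1C(=O)C(C(C)C)=C(OC)C2=O | intermediate
31 | 7α-acetoxy-6,7-dihydroicetexone | CC(=O)O[C@@H]1C[C@@H]2[C@]3(CCC[C@]2(C)C(=O)O3)CC2=C1C(=O)C(C(C)C)=C(O)C2=O | target

## Step count and risks

Total step count: 17. Longest linear sequence: 13 steps (steps 5–17, from 3-methylbutanoyl chloride); the ring A branch is steps 1–4.

Steps most likely to fail:

Step 12. The metal carbene may be diverted by insertion into the activated allylic C11–H bond or by cyclopropanation of the vinyl group before the ketone captures it, or the ylide may undergo proton transfer because addition to an unactivated alkene is slow. The fallback oxidises first and cyclises second. It sets out from 20: HF·pyridine removes the silyl group to give the diol (1S,2S)-2-[(5E)-3-diazo-2,7-dihydroxy-6-methoxy-4-oxo-5-(propan-2-yl)nona-5,8-dien-1-yl]-N-methoxy-N,1-dimethyl-3-oxocyclohexane-1-carboxamide F1. Dess–Martin periodinane then oxidises both carbinols to the vinyl ketone (1S,2S)-2-[(5E)-3-diazo-6-methoxy-2,4,7-trioxo-5-(propan-2-yl)nona-5,8-dien-1-yl]-N-methoxy-N,1-dimethyl-3-oxocyclohexane-1-carboxamide F2. Rh2(OAc)4 then effects the same ylide formation and cycloaddition onto an electron-poor enone, which has no C11–H bond and should react faster, and the route is rejoined at 25 (DBU and CSA as in step 14 then give 27).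

Step 2. The zinc enolate is a weak nucleophile, so ring closure may lag and the enolate may simply be protonated on work-up. The fallback sets out from 3: the conjugate addition is quenched with Me3SiCl to give the isolable silyl enol ether 2-iodoethyl (1S)-1-methyl-3-(trimethylsilyloxy)cyclohex-2-ene-1-carboxylate F3. MeLi in THF/DMPU then releases the regiodefined lithium enolate, which closes the lactone by the same tether-controlled alkylation, and the route is rejoined at 5.

Step 15. Hydride delivery may show poor facial selectivity or prefer the α face, giving the 7β-alcohol. The fallback sets out from 27: the reduction is carried through to the epimeric alcohol 7β-hydroxy-12-methoxy-11,14-dioxoicetexa-8,12-dien-19,10β-olide F4, and a Mitsunobu esterification (AcOH, PPh3, diisopropyl azodicarboxylate, THF) inverts C7 to give the 7α-acetate directly; the route is rejoined at 30 and step 16 is skipped.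

Further compounds
F1 | step 12 | (1S,2S)-2-[(5E)-3-diazo-2,7-dihydroxy-6-methoxy-4-oxo-5-(propan-2-yl)nona-5,8-dien-1-yl]-N-methoxy-N,1-dimethyl-3-oxocyclohexane-1-carboxamide | CON(C)C(=O)[C@@]1(C)CCCC(=O)[C@H]1CC(O)C(=[N+]=[N-])C(=O)/C(C(C)C)=C(/OC)C(O)C=C
F2 | step 12 | (1S,2S)-2-[(5E)-3-diazo-6-methoxy-2,4,7-trioxo-5-(propan-2-yl)nona-5,8-dien-1-yl]-N-methoxy-N,1-dimethyl-3-oxocyclohexane-1-carboxamide | CON(C)C(=O)[C@@]1(C)CCCC(=O)[C@H]1CC(=O)C(=[N+]=[N-])C(=O)/C(C(C)C)=C(/OC)C(=O)C=C
F3 | step 2 | 2-iodoethyl (1S)-1-methyl-3-(trimethylsilyloxy)cyclohex-2-ene-1-carboxylate | ICCOC(=O)[C@@]1(C)CCCC(O[Si](C)(C)C)=C1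
F4 | step 15 | 7β-hydroxy-12-methoxy-11,14-dioxoicetexa-8,12-dien-19,10β-olide | O[C@H]1C[C@@H]2[C@]3(CCC[C@]2(C)C(=O)O3)CC2=C1C(=O)C(C(C)C)=C(OC)C2=O
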